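**Retrosynthetic overview**
- Ring B (the 2,3-dihydro-4H-pyran-4-one) is opened last at its enol-ether O–C(sp2) bond, giving the hydroxy enol 14; the C2–O bond is never broken, so C2 keeps its configuration.
- Ring A (the δ-lactone) is cut at the lactone O–CH(decyl) alkyl bond and at the ring-fusion C=C, a formal [3+3] disconnection into a γ-hydroxy ketone and an oxalic acid half-ester.
- Enabling feature: the fusion carbon that carries the ring-B oxygen and the lactone carbonyl next to it are two adjacent carbons at the carboxylic-acid oxidation level (an oxalyl unit). The other fusion carbon is the α-carbon of the ring-B ketone, and the decyl carbinol is γ to that ketone, so the lactone enol is the Claisen adduct of a ketone and an oxalate.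
- The acyclic C23 hydroxy ketone 10 comes from acetylene as a linchpin between two terminal epoxides, which supply both stereocentres; the internal alkyne is a latent ketone, hydrated under the direction of the free hydroxyl.
- Order of ring formation: ring A (step 6), then ring B (step 7).

Key step: step 6

Remark: 1, 3, 6 and 11 are taken as catalogue chemicals; 10 is drawn as the open-chain hydroxy ketone although it will equilibrate with its five-membered cyclic hemiketal, and only the open form reacts in step 6. TBS = tert-butyldimethylsilyl.

**Step 1**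
Reactants: 1 rac-1,2-epoxynonane
Product: 2 (S)-1,2-epoxynonane
Conditions: (S,S)-(salen)Co(OAc) (0.5 mol %; salen = N,N'-bis(3,5-di-tert-butylsalicylidene)-1,2-cyclohexanediamine dianion), H2O (0.55 equiv), neat, 0 °C to rt; distillation
Reagents that add atoms: none
Why: Hydrolytic kinetic resolution of a terminal epoxide, in which the (S,S)-configured acetate of trivalent cobalt should hydrolyse the (R)-epoxide much faster, so that unreacted 2 is recovered with the future ring-B carbinol carbon defined.

**Step 2**
Reactants: 2 (S)-1,2-epoxynonane; 3 lithium acetylide–ethylenediamine complex (LiC≡CH·H2NCH2CH2NH2)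
Product: 4 (S)-undec-1-yn-4-ol
Conditions: DMSO, 0 °C to rt; aq. NH4Cl
Reagents that add atoms: none
Why: SN2 opening of the terminal epoxide by acetylide at the unsubstituted carbon, which leaves the C–O bond of the stereocentre untouched (retention).

**Step 3**
Reactants: 4 (S)-undec-1-yn-4-ol
Product: 5 (S)-tert-butyldimethyl(undec-1-yn-4-yloxy)silane
Conditions: TBSCl, imidazole, DMF, rt
Reagents that add atoms: tert-butyldimethylsilyl chloride, CC(C)(C)[Si](C)(C)Cl
Why: Standard silylation of a secondary alcohol, which masks the hydroxyl that must not direct the later hydration or enter the esterification.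

**Step 4**
Reactants: 5 (S)-tert-butyldimethyl(undec-1-yn-4-yloxy)silane; 6 (R)-1,2-epoxydodecane
Product: 8 (11R,16S)-16-[(tert-butyldimethylsilyl)oxy]tricos-13-yn-11-ol, via lithium acetylide 7 (not isolated)
Conditions: n-BuLi, THF, −78 °C; BF3·OEt2; then 6, −78 °C; aq. NH4Cl
Reagents that add atoms: none
Why: BF3-promoted alkynylation of a terminal epoxide at its CH2 carbon, so the configuration of 6 is carried over unchanged as the (R)-carbinol C11.

**Step 5**
Reactants: 8 (11R,16S)-16-[(tert-butyldimethylsilyl)oxy]tricos-13-yn-11-ol
Product: 10 (8S,13R)-8-[(tert-butyldimethylsilyl)oxy]-13-hydroxytricosan-10-one, via cyclic enol ether 9 (not isolated)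
Conditions: Ph3PAuNTf2 (2 mol %), THF/H2O 10:1, rt
Reagents that add atoms: water, O
Why: Hydroxyl-directed alkyne hydration by 5-endo-dig hydroalkoxylation with cationic monovalent gold and hydrolysis of the resulting enol ether; the free hydroxyl can only reach the remote alkyne carbon, so the ketone should appear γ to the free carbinol and β to the silyl ether.

**Step 6**
Reactants: 10 (8S,13R)-8-[(tert-butyldimethylsilyl)oxy]-13-hydroxytricosan-10-one; 11 ethyl hydrogen oxalate
Product: 13 (S)-4-{(S)-3-[(tert-butyldimethylsilyl)oxy]decanoyl}-6-decyl-3-hydroxy-5,6-dihydro-2H-pyran-2-one, via mixed oxalate diester 12 (not isolated)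
Conditions: 11 (1.5 equiv), Bu3P=CHCN (1.5 equiv), toluene, rt to 50 °C; then THF, LiN(SiMe3)2 (3 equiv), −78 to 0 °C; aq. HCl
Reagents that add atoms: none
Why: Bu3P=CHCN is protonated by the strongly acidic half-ester, the C13 hydroxyl of 10 is transferred to phosphorus and the oxalate carboxylate displaces the alkoxyphosphonium group by SN2 (Mitsunobu esterification), forming the alkyl C–O bond of the future lactone with inversion; LiN(SiMe3)2 then generates the ketone enolate, whose C11 carbon adds to the ethyl-ester carbonyl of the oxalate and expels ethoxide (Dieckmann/intramolecular Claisen condensation), forming the ring-fusion C–C bond and leaving the product as its stabilised tricarbonyl enolate. The closest known reaction types are the Mitsunobu inversion of secondary alcohols with acidic carboxylic acids and the Claisen condensation of ketone enolates with dialkyl oxalates to 2,4-dioxo esters, joined here as a formal [3+3] annulation. Ring A is closed in the second event by a 6-(enolexo)-exo-trig attack of the enolate carbon on the distal oxalate carbonyl. The only new stereocentre, the decyl-bearing lactone carbon, is controlled by the stereospecific SN2 inversion, (R)-carbinol to (S)-ester, so it is set by epoxide 6 and not by the remote silyloxy centre. The step needs C–C bond formation at C11 and not at C9, and survival of the β-silyloxy ketone: only the C11 enolate can reach an oxalate carbonyl through a six-membered transition state (the C9 enolate would have to close an eight-membered ring and should return by proton exchange), the acidic product enolate drains the equilibrium, and the lithium counter-ion at low temperature should suppress β-elimination of the silyloxy group. The by-products of the first stage (Bu3P=O, MeCN) are neutral and non-nucleophilic, so the base can be added to the same flask.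

**Step 7**
Reactants: 13 (S)-4-{(S)-3-[(tert-butyldimethylsilyl)oxy]decanoyl}-6-decyl-3-hydroxy-5,6-dihydro-2H-pyran-2-one
Product: 15 (2S,6S)-6-decyl-2-heptyl-2,3,5,6-tetrahydro-4H,8H-pyrano[3,4-b]pyran-4,8-dione, via hydroxy enol 14 (not isolated)
Conditions: HF·pyridine, MeCN, 0 °C to rt; then TsOH·H2O (cat.), 4 Å molecular sieves, CH2Cl2, rt if the hemiketal persists
Reagents that add atoms: none
Why: Desilylation followed by cyclodehydration of a δ-hydroxy-β-dicarbonyl to a 2,3-dihydro-4H-pyran-4-one (vinylogous esterification): the freed hydroxyl adds to the enolised α-keto-lactone carbon and water is lost, closing ring B without breaking the C2–O bond, so the (S) configuration is kept.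

**Compound list**
1 | rac-1,2-epoxynonane (2-heptyloxirane) | CCCCCCCC1CO1 | starting material
2 | (S)-1,2-epoxynonane | CCCCCCC[C@H]1CO1 | intermediate
3 | lithium acetylide–ethylenediamine complex | [Li+].[C-]#C.NCCN | starting material
4 | (S)-undec-1-yn-4-ol | CCCCCCC[C@H](O)CC#C | intermediate
5 | (S)-tert-butyldimethyl(undec-1-yn-4-yloxy)silane | CCCCCCC[C@H](O[Si](C)(C)C(C)(C)C)CC#C | intermediate
6 | (R)-1,2-epoxydodecane | CCCCCCCCCC[C@@H]1CO1 | starting material
7 | lithium acetylide of 5 (formed in the flask) | CCCCCCC[C@H](O[Si](C)(C)C(C)(C)C)CC#C[Li] | intermediate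
8 | (11R,16S)-16-[(tert-butyldimethylsilyl)oxy]tricos-13-yn-11-ol | CCCCCCC[C@H](O[Si](C)(C)C(C)(C)C)CC#CC[C@H](O)CCCCCCCCCC | intermediate
9 | tert-butyl({(S)-1-[(R)-5-decyl-4,5-dihydrofuran-2-yl]nonan-2-yl}oxy)dimethylsilane (cyclic enol ether, formed in the flask) | CCCCCCCCCC[C@@H]1CC=C(C[C@H](CCCCCCC)O[Si](C)(C)C(C)(C)C)O1 | intermediate
10 | (8S,13R)-8-[(tert-butyldimethylsilyl)oxy]-13-hydroxytricosan-10-one | CCCCCCC[C@H](O[Si](C)(C)C(C)(C)C)CC(=O)CC[C@H](O)CCCCCCCCCC | intermediate
11 | ethyl hydrogen oxalate | CCOC(=O)C(=O)O | starting material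
12 | ethyl (11S,16S)-16-[(tert-butyldimethylsilyl)oxy]-14-oxotricosan-11-yl oxalate (formed in the flask) | CCCCCCC[C@H](O[Si](C)(C)C(C)(C)C)CC(=O)CC[C@@H](OC(=O)C(=O)OCC)CCCCCCCCCC | intermediate
13 | (S)-4-{(S)-3-[(tert-butyldimethylsilyl)oxy]decanoyl}-6-decyl-3-hydroxy-5,6-dihydro-2H-pyran-2-one | CCCCCCCCCC[C@H]1CC(C(=O)C[C@H](CCCCCCC)O[Si](C)(C)C(C)(C)C)=C(O)C(=O)O1 | intermediate
14 | (S)-6-decyl-3-hydroxy-4-[(S)-3-hydroxydecanoyl]-5,6-dihydro-2H-pyran-2-one (formed in the flask) | CCCCCCCCCC[C@H]1CC(C(=O)C[C@H](CCCCCCC)O)=C(O)C(=O)O1 | intermediate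
15 | (2S,6S)-6-decyl-2-heptyl-2,3,5,6-tetrahydro-4H,8H-pyrano[3,4-b]pyran-4,8-dione | CCCCCCCCCC[C@H]1CC2=C(O[C@@H](CCCCCCC)CC2=O)C(=O)O1 | target

**Step count and risks**
Total step count: 7. Longest linear sequence: 7 (steps 1 to 7; epoxide 6 and acid 11 enter as purchased side components).

Steps most likely to fail:

1. Step 6 (key step). The invertive esterification may lose stereochemical fidelity if the ketone oxygen takes part in the displacement at the activated carbinol (net retention, or diversion to a cyclic enol ether). The condensation in the same flask may also be diverted by enolisation toward the silyloxy side followed by β-elimination. Fallback: give up the inversion and separate the two events. It sets out from 5. The lithium acetylide 7 is added under BF3·OEt2 to purchased (S)-1,2-epoxydodecane F1 to give (11S,16S)-16-[(tert-butyldimethylsilyl)oxy]tricos-13-yn-11-ol F2. F2 is hydrated as in step 5, through the epimeric cyclic enol ether F3, to (8S,13S)-8-[(tert-butyldimethylsilyl)oxy]-13-hydroxytricosan-10-one F4. O-Acylation of F4 with ethyl chlorooxalate and pyridine in CH2Cl2 at 0 °C (retention, no activation of the carbinol carbon) gives the oxalate 12 as an isolated compound. A separate Dieckmann condensation under soft enolisation (MgBr2·OEt2, i-Pr2NEt, CH2Cl2, rt) then closes ring A, and the fallback comes back to the route at 13.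

2. Step 5. The hydration may lose its regiocontrol if the silyl ether oxygen or external water competes with the free hydroxyl for the gold-activated alkyne, and the silyl ether may be cleaved by adventitious acid. Fallback: install the carbonyl before the carbon chain is completed. It sets out from 5. Markovnikov hydration of the terminal alkyne (Ph3PAuNTf2, MeOH/H2O) gives (S)-4-[(tert-butyldimethylsilyl)oxy]undecan-2-one F5. Condensation with 1,1-dimethylhydrazine gives its N,N-dimethylhydrazone F6. Kinetic deprotonation at the methyl group with LiN(i-Pr)2 and alkylation with epoxide 6 gives (8S,13R)-8-[(tert-butyldimethylsilyl)oxy]-10-(2,2-dimethylhydrazinylidene)tricosan-13-ol F7. Hydrolysis of the hydrazone with aqueous CuCl2 comes back to the route at 10.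

3. Step 7. Under acid the freed β-hydroxy ketone may eliminate to the enone and re-close by oxa-Michael addition, which would erode the C2 configuration, or the ring closure may stop at the hemiketal stage. Fallback: separate deprotection from dehydration and run the dehydration without acid. It sets out from 13. Buffered desilylation (Bu4NF/AcOH, THF, 0 °C) gives the hydroxy enol 14, which should close to the bicyclic hemiketal (2S,6S)-6-decyl-2-heptyl-8a-hydroxyhexahydropyrano[3,4-b]pyran-4,8-dione F8 (configuration at C4a and C8a open). Elimination of its tertiary hydroxyl with methyl N-(triethylammoniosulfonyl)carbamate (Burgess reagent, benzene, rt) introduces the ring-fusion double bond and comes back to the route at 15.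

**Further compounds**
F1 | step 6 | (S)-1,2-epoxydodecane (purchased) | CCCCCCCCCC[C@H]1CO1
F2 | step 6 | (11S,16S)-16-[(tert-butyldimethylsilyl)oxy]tricos-13-yn-11-ol | CCCCCCC[C@H](O[Si](C)(C)C(C)(C)C)CC#CC[C@@H](O)CCCCCCCCCC
F3 | step 6 | tert-butyl({(S)-1-[(S)-5-decyl-4,5-dihydrofuran-2-yl]nonan-2-yl}oxy)dimethylsilane (formed in the flask) | CCCCCCCCCC[C@H]1CC=C(C[C@H](CCCCCCC)O[Si](C)(C)C(C)(C)C)O1
F4 | step 6 | (8S,13S)-8-[(tert-butyldimethylsilyl)oxy]-13-hydroxytricosan-10-one | CCCCCCC[C@H](O[Si](C)(C)C(C)(C)C)CC(=O)CC[C@@H](O)CCCCCCCCCC
F5 | step 5 | (S)-4-[(tert-butyldimethylsilyl)oxy]undecan-2-one | CCCCCCC[C@H](O[Si](C)(C)C(C)(C)C)CC(C)=O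
F6 | step 5 | (S)-4-[(tert-butyldimethylsilyl)oxy]undecan-2-one N,N-dimethylhydrazone | CCCCCCC[C@H](O[Si](C)(C)C(C)(C)C)CC(C)=NN(C)C
F7 | step 5 | (8S,13R)-8-[(tert-butyldimethylsilyl)oxy]-10-(2,2-dimethylhydrazinylidene)tricosan-13-ol | CCCCCCC[C@H](O[Si](C)(C)C(C)(C)C)CC(CC[C@H](O)CCCCCCCCCC)=NN(C)C
F8 | step 7 | (2S,6S)-6-decyl-2-heptyl-8a-hydroxyhexahydropyrano[3,4-b]pyran-4,8-dione | CCCCCCCCCC[C@H]1CC2C(=O)C[C@H](CCCCCCC)OC2(O)C(=O)O1
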